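**Plan**

1. Retrosynthesis (target numbered as 6-oxabicyclo[3.2.2]nonane: C-1 CH bridgehead, C-2 ketone, C-3 allyl, C-4 =CH, C-5 ketal bridgehead, O-6, C-7 lactone C=O, C-8 aryl, C-9 methyl): O-6 is removed first (Baeyer–Villiger retron), giving a bicyclo[3.2.1]oct-3-ene-2,8-dione; a carbonyl is then restored at C-4 (cyclic 1,3-dione); finally C-1–C-2 and C-4–C-5 are cut together.
2. Enabling feature: after removal of O-6, C-1 and C-5 are the α and α′ carbons of a cyclopentanone (ring C-1/C-7/C-5/C-9/C-8). The bridge C-2/C-3/C-4 is a 2-allyl-1,3-dicarbonyl unit one deoxygenation away from the enone, so an allylmalonyl dichloride can span the ring by double C-acylation.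
3. Forward order: the cyclopentane is built first from (S)-4-silyloxycyclopentenone by two copper-mediated conjugate additions; the six- and seven-membered carbocycles of the bicycle then close in one operation; the extra oxygen at C-4 is removed by carbonyl transposition; the lactone oxygen is inserted last.
4. Stereochemistry: the single chiral-pool centre sets C-9 (methyl anti to OSi) and is then eliminated; C-9 sets C-8 (aryl anti to methyl). C-1 and C-5 follow from bridging the ring face anti to the aryl group, and C-5 migrates with retention in the Baeyer–Villiger step.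

Key step: step 6

Remark on the chemistry: trione 10 is an enolized cyclic 1,3-dione and is drawn and named as one enol tautomer; compounds 3, 4 and 6 are carried as epimer mixtures at the methoxy-bearing carbon, which is enolized in step 6 and then fixed as a bridgehead.

**Step 1**
Reactants: 1 (4S)-4-[(tert-butyldimethylsilyl)oxy]cyclopent-2-en-1-one
Product: 2 tert-butyl(dimethyl){[(1S,2S)-2-methyl-4-[(trimethylsilyl)oxy]cyclopent-3-en-1-yl]oxy}silane
Conditions: MeMgBr, CuBr·SMe2 (10 mol %), TMSCl, THF, −78 °C
Reagents that add atoms: methylmagnesium bromide C[Mg]Br; chlorotrimethylsilane C[Si](C)(C)Cl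
Why: Copper-catalysed conjugate addition of the Grignard reagent (TMSCl-accelerated) should occur anti to the C-4 silyloxy group, which sets the methyl-bearing centre, and the enolate is trapped as the silyl enol ether on the side that is to carry the methoxy group.

**Step 2**
Reactants: 2 tert-butyl(dimethyl){[(1S,2S)-2-methyl-4-[(trimethylsilyl)oxy]cyclopent-3-en-1-yl]oxy}silane
Product: 3 (3S,4S)-4-[(tert-butyldimethylsilyl)oxy]-2-methoxy-3-methylcyclopentan-1-one (C-2 epimers)
Conditions: PhIO, BF3·OEt2, MeOH/CH2Cl2, −70 to −20 °C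
Reagents that add atoms: methanol CO
Why: Hypervalent-iodine α-oxidation of a silyl enol ether in methanol (α-methoxylation through the α-iodanyl ketone) should place OMe on the former enol carbon only; the new centre is left uncontrolled because it is later enolized.

**Step 3**
Reactants: 3 (3S,4S)-4-[(tert-butyldimethylsilyl)oxy]-2-methoxy-3-methylcyclopentan-1-one
Product: 4 (4R)-5-methoxy-4-methylcyclopent-2-en-1-one (C-5 epimers)
Conditions: DBU, CH2Cl2, 0 °C
Reagents that add atoms: none
Why: E1cB β-elimination of the silanol through the α′-enolate should give the transposed enone, in which the methyl-bearing carbon is now the γ-stereocentre.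

**Step 4**
Reactants: 4 (4R)-5-methoxy-4-methylcyclopent-2-en-1-one; 5 (3,4,5-trimethoxyphenyl)magnesium bromide
Product: 6 trimethyl{[(3R,4R)-5-methoxy-4-methyl-3-(3,4,5-trimethoxyphenyl)cyclopent-1-en-1-yl]oxy}silane (C-5 epimers)
Conditions: CuBr·SMe2 (10 mol %), TMSCl, THF, −78 °C
Reagents that add atoms: chlorotrimethylsilane C[Si](C)(C)Cl
Why: A second copper-catalysed conjugate addition should deliver the aryl group anti to the neighbouring methyl group (trans relationship) and leave the silyl enol ether double bond toward the CH next to the aryl-bearing carbon, as the key step requires.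

**Step 5**
Reactants: 7 2-(prop-2-en-1-yl)propanedioic acid (allylmalonic acid)
Product: 8 2-(prop-2-en-1-yl)propanedioyl dichloride
Conditions: SOCl2, DMF (cat.), 50 °C; distillation
Reagents that add atoms: thionyl chloride O=S(Cl)Cl
Why: Standard acyl chloride formation from a malonic acid with thionyl chloride.

**Step 6**
Reactants: 6 trimethyl{[(3R,4R)-5-methoxy-4-methyl-3-(3,4,5-trimethoxyphenyl)cyclopent-1-en-1-yl]oxy}silane; 8 2-(prop-2-en-1-yl)propanedioyl dichloride
Product: 10 (1S,5R,6R,7R)-4-hydroxy-1-methoxy-7-methyl-3-(prop-2-en-1-yl)-6-(3,4,5-trimethoxyphenyl)bicyclo[3.2.1]oct-3-ene-2,8-dione, via keto acid chloride 9 (not isolated)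
Conditions: Et2O, −20 °C to rt
Reagents that add atoms: none
Why: Effenberger cyclization (double C-acylation of a ketone enol ether by a malonyl dichloride): the enol carbon of 6 attacks one COCl of 8 anti to the adjacent aryl group with loss of Me3SiCl to give 9, and the second COCl (as such or as the derived acylketene) then acylates the methoxy-bearing α′-carbon through the cross enol. The closest known reaction type is the cyclization of cyclohexanone silyl or methyl enol ethers with malonyl dichloride to bicyclo[3.3.1]nonane-2,4,9-triones. The second C–C bond closes two rings at once: the cyclohexane-1,3-dione ring by a 6-(enolendo)-exo-trig acylation, and the seven-membered ring of the bicyclo[3.2.1]octane by the same bond counted as 7-(enolexo)-exo-trig. Both bridgehead centres are set by the ring face that the three-carbon bridge spans: the acylated carbon of 9 is epimerizable as a β-dicarbonyl, and both the kinetic anti-acylation and the less crowded closure (Curtin–Hammett) should put the bridge anti to the aryl group (aryl exo, methyl endo), after which the methoxy bridgehead has no freedom. The step needs acylation at the aryl-side carbon first, which the regiodefined enol ether from step 4 secures, and C- over O-acylation in the ring closure, which is favoured by non-basic, chloride-containing conditions under which an O-acyl enol lactone can revert.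

**Step 7**
Reactants: 10 (1S,5R,6R,7R)-4-hydroxy-1-methoxy-7-methyl-3-(prop-2-en-1-yl)-6-(3,4,5-trimethoxyphenyl)bicyclo[3.2.1]oct-3-ene-2,8-dione
Product: 11 (1S,5R,6R,7R)-1-methoxy-7-methyl-3-(prop-2-en-1-yl)-4-{[tri(propan-2-yl)silyl]oxy}-6-(3,4,5-trimethoxyphenyl)bicyclo[3.2.1]oct-3-ene-2,8-dione
Conditions: TIPSOTf, Et3N, CH2Cl2, −78 °C
Reagents that add atoms: triisopropylsilyl trifluoromethanesulfonate CC(C)[Si](OS(=O)(=O)C(F)(F)F)(C(C)C)C(C)C
Why: Kinetic O-silylation of the cyclic vinylogous acid with a bulky silyl triflate should occur at the enol oxygen next to the CH bridgehead, because the other oxygen is flanked by the bridgehead OMe and the endo methyl group.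

**Step 8**
Reactants: 11 (1S,5R,6R,7R)-1-methoxy-7-methyl-3-(prop-2-en-1-yl)-4-{[tri(propan-2-yl)silyl]oxy}-6-(3,4,5-trimethoxyphenyl)bicyclo[3.2.1]oct-3-ene-2,8-dione
Product: 13 (1S,5R,6R,7R)-8-hydroxy-5-methoxy-6-methyl-3-(prop-2-en-1-yl)-7-(3,4,5-trimethoxyphenyl)bicyclo[3.2.1]oct-3-en-2-one (C-8 epimers), via diol 12 (not isolated)
Conditions: i-Bu2AlH, CH2Cl2, −78 to −20 °C; then 1 M HCl, THF, 0 °C to rt
Reagents that add atoms: none
Why: Stork–Danheiser-type 1,3-carbonyl transposition: hydride reduces the vinylogous-ester carbonyl (and the bridging ketone), and acid then expels water and silanol to leave the enone carbonyl next to the CH bridgehead.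

**Step 9**
Reactants: 13 (1S,5R,6R,7R)-8-hydroxy-5-methoxy-6-methyl-3-(prop-2-en-1-yl)-7-(3,4,5-trimethoxyphenyl)bicyclo[3.2.1]oct-3-en-2-one
Product: 14 (1R,5R,6R,7R)-5-methoxy-6-methyl-3-(prop-2-en-1-yl)-7-(3,4,5-trimethoxyphenyl)bicyclo[3.2.1]oct-3-ene-2,8-dione
Conditions: Dess–Martin periodinane, CH2Cl2, rt
Reagents that add atoms: none
Why: Dess–Martin oxidation should return the bridging secondary alcohol to the ketone under neutral conditions that spare the allyl group and avoid retro-aldol opening.

**Step 10**
Reactants: 14 (1R,5R,6R,7R)-5-methoxy-6-methyl-3-(prop-2-en-1-yl)-7-(3,4,5-trimethoxyphenyl)bicyclo[3.2.1]oct-3-ene-2,8-dione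
Product: 15 (1R,5S,8R,9R)-5-methoxy-9-methyl-3-(prop-2-en-1-yl)-8-(3,4,5-trimethoxyphenyl)-6-oxabicyclo[3.2.2]non-3-ene-2,7-dione
Conditions: Me3SiOOSiMe3, Me3SiOTf (10 mol %), CH2Cl2, −78 to −30 °C
Reagents that add atoms: bis(trimethylsilyl) peroxide C[Si](C)(C)OO[Si](C)(C)C
Why: Baeyer–Villiger oxidation with a silyl peroxide and a silyl triflate, an oxidant that leaves C=C bonds alone, should attack the strained non-conjugated bridging ketone; the tertiary, methoxy-bearing bridgehead migrates with retention in preference to the acyl-substituted CH, so oxygen enters between C-8 and C-5 of 14.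

**Compound list**

1 | (4S)-4-[(tert-butyldimethylsilyl)oxy]cyclopent-2-en-1-one | O=C1C=C[C@@H](O[Si](C)(C)C(C)(C)C)C1 | starting material
2 | tert-butyl(dimethyl){[(1S,2S)-2-methyl-4-[(trimethylsilyl)oxy]cyclopent-3-en-1-yl]oxy}silane | C[Si](C)(C)OC1=C[C@H](C)[C@@H](O[Si](C)(C)C(C)(C)C)C1 | intermediate
3 | (3S,4S)-4-[(tert-butyldimethylsilyl)oxy]-2-methoxy-3-methylcyclopentan-1-one (C-2 epimers) | COC1[C@H](C)[C@@H](O[Si](C)(C)C(C)(C)C)CC1=O | intermediate
4 | (4R)-5-methoxy-4-methylcyclopent-2-en-1-one (C-5 epimers) | COC1[C@H](C)C=CC1=O | intermediate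
5 | (3,4,5-trimethoxyphenyl)magnesium bromide (THF solution) | COc1cc([Mg]Br)cc(OC)c1OC | starting material
6 | trimethyl{[(3R,4R)-5-methoxy-4-methyl-3-(3,4,5-trimethoxyphenyl)cyclopent-1-en-1-yl]oxy}silane (C-5 epimers) | COC1[C@H](C)[C@@H](c2cc(OC)c(OC)c(OC)c2)C=C1O[Si](C)(C)C | intermediate
7 | 2-(prop-2-en-1-yl)propanedioic acid | C=CCC(C(=O)O)C(=O)O | starting material
8 | 2-(prop-2-en-1-yl)propanedioyl dichloride | C=CCC(C(=O)Cl)C(=O)Cl | intermediate
9 | 2-{[(2R,3R)-4-methoxy-3-methyl-5-oxo-2-(3,4,5-trimethoxyphenyl)cyclopentyl]carbonyl}pent-4-enoyl chloride (other centres undefined, enolizable) | C=CCC(C(=O)Cl)C(=O)C1C(=O)C(OC)[C@H](C)[C@H]1c1cc(OC)c(OC)c(OC)c1 | intermediate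
10 | (1S,5R,6R,7R)-4-hydroxy-1-methoxy-7-methyl-3-(prop-2-en-1-yl)-6-(3,4,5-trimethoxyphenyl)bicyclo[3.2.1]oct-3-ene-2,8-dione (enol tautomer of the 2,4,8-trione) | C=CCC1=C(O)[C@@H]2C(=O)[C@](OC)(C1=O)[C@H](C)[C@H]2c3cc(OC)c(OC)c(OC)c3 | intermediate
11 | (1S,5R,6R,7R)-1-methoxy-7-methyl-3-(prop-2-en-1-yl)-4-{[tri(propan-2-yl)silyl]oxy}-6-(3,4,5-trimethoxyphenyl)bicyclo[3.2.1]oct-3-ene-2,8-dione | C=CCC1=C(O[Si](C(C)C)(C(C)C)C(C)C)[C@@H]2C(=O)[C@](OC)(C1=O)[C@H](C)[C@H]2c3cc(OC)c(OC)c(OC)c3 | intermediate
12 | (1S,5S,6R,7R)-1-methoxy-7-methyl-3-(prop-2-en-1-yl)-4-{[tri(propan-2-yl)silyl]oxy}-6-(3,4,5-trimethoxyphenyl)bicyclo[3.2.1]oct-3-ene-2,8-diol (carbinol centres C-2 and C-8 undefined) | C=CCC1=C(O[Si](C(C)C)(C(C)C)C(C)C)[C@@H]2C(O)[C@](OC)(C1O)[C@H](C)[C@H]2c3cc(OC)c(OC)c(OC)c3 | intermediate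
13 | (1S,5R,6R,7R)-8-hydroxy-5-methoxy-6-methyl-3-(prop-2-en-1-yl)-7-(3,4,5-trimethoxyphenyl)bicyclo[3.2.1]oct-3-en-2-one (C-8 epimers) | C=CCC1=C[C@@]2(OC)C(O)[C@@H](C1=O)[C@H](c1cc(OC)c(OC)c(OC)c1)[C@H]2C | intermediate
14 | (1R,5R,6R,7R)-5-methoxy-6-methyl-3-(prop-2-en-1-yl)-7-(3,4,5-trimethoxyphenyl)bicyclo[3.2.1]oct-3-ene-2,8-dione | C=CCC1=C[C@@]2(OC)C(=O)[C@@H](C1=O)[C@H](c1cc(OC)c(OC)c(OC)c1)[C@H]2C | intermediate
15 | (1R,5S,8R,9R)-5-methoxy-9-methyl-3-(prop-2-en-1-yl)-8-(3,4,5-trimethoxyphenyl)-6-oxabicyclo[3.2.2]non-3-ene-2,7-dione | C=CCC1=C[C@@]2(OC)OC(=O)[C@@H](C1=O)[C@H](c1cc(OC)c(OC)c(OC)c1)[C@H]2C | target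

**Step count**

Total steps: 10. Longest linear sequence: 9 (steps 1–4 and 6–10, from 1).

**Steps most likely to fail**

Step 6. The ring closure may go through the enol oxygen (O-acylation to a fused hydroxypyranone), or the monosubstituted acid chloride may lose HCl to an acylketene that oligomerizes before the second C-acylation; the closure may also take the aryl face. Fallback: setting out from 6, the cyclization is run with unsubstituted malonyl dichloride, the reagent for which this double C-acylation is established, to give the 3-unsubstituted bicyclic trione F1. The allyl group is then put on carbon by Tsuji–Trost allylation of the vinylogous acid (allyl methyl carbonate, Pd(PPh3)4, THF), which returns to the route at 10.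

Step 7. Silylation may occur on the enol oxygen next to the methoxy bridgehead (for example through a tautomer or chelation preference), which would transpose the carbonyl to the wrong side in step 8. Fallback: setting out from 10, that regiochemical preference is used instead of opposed. Triflation (KHMDS, PhNTf2, THF, −78 °C) should give the enol triflate F2 on the oxygen next to the methoxy bridgehead, and hydrogenolysis of the C–OTf bond (Pd(OAc)2, PPh3, Bu3N, HCO2H, DMF, 60 °C) then gives the enone directly, returning at 14 and bypassing 11–13.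

Step 10. The allyl double bond may be oxidized in competition with the ketone, or the Lewis acid may ionize the acylated ketal bridgehead of the product. Fallback: setting out from 14, the terminal alkene is masked by bromine addition (pyridinium tribromide, 1 equiv, CH2Cl2, −78 °C) to give the dibromide F3. Buffered peracid Baeyer–Villiger oxidation (mCPBA, NaHCO3, CH2Cl2) gives the dibromo lactone F4, and iodide-induced debromination (NaI, acetone) returns the alkene at 15.

**Further compounds**

F1 | step 6 | 3-unsubstituted analogue of trione 10 (enol tautomer, same configuration at the four ring stereocentres) | C1=C(O)[C@@H]2C(=O)[C@](OC)(C1=O)[C@H](C)[C@H]2c3cc(OC)c(OC)c(OC)c3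
F2 | step 7 | enol trifluoromethanesulfonate of 10 on the oxygen next to the methoxy bridgehead (4-triflyloxy derivative of 14) | C=CCC1=C(OS(=O)(=O)C(F)(F)F)[C@@]2(OC)C(=O)[C@@H](C1=O)[C@H](c1cc(OC)c(OC)c(OC)c1)[C@H]2C
F3 | step 10 | 3-(2,3-dibromopropyl) analogue of dione 14 (CHBr centre undefined) | BrCC(Br)CC1=C[C@@]2(OC)C(=O)[C@@H](C1=O)[C@H](c1cc(OC)c(OC)c(OC)c1)[C@H]2C
F4 | step 10 | 3-(2,3-dibromopropyl) analogue of lactone 15 (CHBr centre undefined) | BrCC(Br)CC1=C[C@@]2(OC)OC(=O)[C@@H](C1=O)[C@H](c1cc(OC)c(OC)c(OC)c1)[C@H]2C
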